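**Retrosynthetic overview**

1. The target is a cis-fused 1,2-dioxane/γ-lactone (tetrahydrofuro[3,2-c][1,2]dioxin-6-one; O1–O2 peroxide, C3, C4, C4a, lactone O5, C6=O, C7, C7a). Enabling feature: C3 (bonded to O2, CH3, ring C4H2 and chain C1') is a masked ketone at the peroxyketal level, 1,3 to the lactone C4a–O. On the derived cyclic peroxycarbenium ion the group that arrives last enters axially, cis to the C7 methylene on C7a; in the target that group is CH3, so the chain must be on C3 first.
2. Hence C3–CH3 is cut last (methylation of a C3 methyl peroxyketal), and C3–C1' is cut at the acyl level: Pd-catalysed acylation of the C16 trienylzinc reagent with the acid chloride of (S)-4-methylmuconolactone.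
3. Ring order: the lactone (butenolide) ring first, from 4-methylcatechol by enzymatic intradiol C–C cleavage and cycloisomerisation (sets C4a). The 1,2-dioxane ring second, by hydroperoxyketalisation of the chain ketone and 6-exo oxa-Michael closure onto the butenolide (sets C7a, cis-fused).
4. The all-E triene chain comes from a Horner–Wadsworth–Emmons union of a heptadienylphosphonate with 9-bromononanal.

Key step: step 8

Assumption: the bacterial muconate cycloisomerase is taken to give the (4S)-lactone (syn cycloisomerisation with the same facial sense as for cis,cis-muconate); the chiral-pool fallback to the same acid does not depend on this.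

**Route**

Step 1
Reactants: 1 (2E,4E)-hepta-2,4-dienal
Product: 2 (2E,4E)-hepta-2,4-dien-1-ol
Conditions: NaBH4, CeCl3·7H2O, MeOH, 0 °C
Reagents that add atoms: none
Why: Luche 1,2-reduction of the dienal should leave the (E,E)-diene untouched.

Step 2
Reactants: 2 (2E,4E)-hepta-2,4-dien-1-ol
Product: 3 (2E,4E)-1-bromohepta-2,4-diene
Conditions: PBr3 (0.4 equiv), Et2O, −10 °C, dark; used crude
Reagents that add atoms: phosphorus tribromide BrP(Br)Br
Why: Bromination of the primary dienylic alcohol; any SN2' isomer should re-equilibrate to the conjugated linear bromide.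

Step 3
Reactants: 3 (2E,4E)-1-bromohepta-2,4-diene
Product: 4 diethyl [(2E,4E)-hepta-2,4-dien-1-yl]phosphonate
Conditions: P(OEt)3, neat, 110 °C, EtBr distilled off
Reagents that add atoms: triethyl phosphite CCOP(OCC)OCC
Why: Michaelis–Arbuzov reaction of a reactive primary dienylic bromide.

Step 4
Reactants: 5 9-bromononan-1-ol
Product: 6 9-bromononanal
Conditions: Dess–Martin periodinane, NaHCO3, CH2Cl2, rt
Reagents that add atoms: none
Why: Dess–Martin oxidation of a primary alcohol; the primary bromide is inert.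

Step 5
Reactants: 4 diethyl [(2E,4E)-hepta-2,4-dien-1-yl]phosphonate; 6 9-bromononanal
Product: 7 (3E,5E,7E)-16-bromohexadeca-3,5,7-triene
Conditions: LiHMDS, THF, −78 °C; then 6, −78 °C to rt; then I2 (2 mol %), hexane, rt, daylight
Reagents that add atoms: none
Why: Horner–Wadsworth–Emmons olefination through the α-carbon of the pentadienylic phosphonate anion should be E-selective at the new C7=C8 bond; catalytic iodine equilibrates any 7Z isomer to the all-E triene, and the bromide does not react at −78 °C.

Step 6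
Reactants: 8 4-methylcatechol
Product: 10 (S)-4-methylmuconolactone, via 3-methyl-cis,cis-muconic acid 9 (not isolated)
Conditions: catechol 1,2-dioxygenase (intradiol) and muconate cycloisomerase (Mn2+), air, phosphate buffer pH 7.5, 30 °C; then pH 2, EtOAc extraction
Reagents that add atoms: dioxygen O=O
Why: The intradiol dioxygenase cleaves the C1–C2 bond of the catechol with incorporation of both oxygen atoms to give the (2Z,4Z)-muconate, and the cycloisomerase adds the distal carboxylate to the methyl-bearing C3 in a syn 5-exo-trig cycloisomerisation, so the quaternary stereocentre is set by the enzyme (the natural bacterial ortho-cleavage sequence of 4-methylcatechol).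

Step 7
Reactants: 10 (S)-4-methylmuconolactone
Product: 11 2-[(2S)-2-methyl-5-oxo-2,5-dihydrofuran-2-yl]acetyl chloride
Conditions: (COCl)2, DMF (cat.), CH2Cl2, 0 °C to rt; evaporated, used crude
Reagents that add atoms: oxalyl chloride O=C(Cl)C(Cl)=O
Why: Vilsmeier-type acid chloride formation under acidic, base-free conditions, which the butenolide and its quaternary centre should tolerate.

Step 8
Reactants: 7 (3E,5E,7E)-16-bromohexadeca-3,5,7-triene; 11 2-[(2S)-2-methyl-5-oxo-2,5-dihydrofuran-2-yl]acetyl chloride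
Product: 13 (5S)-5-methyl-5-[(11E,13E,15E)-2-oxooctadeca-11,13,15-trien-1-yl]furan-2(5H)-one, via [(9E,11E,13E)-hexadeca-9,11,13-trien-1-yl]zinc bromide 12 (not isolated)
Conditions: Zn dust (activated with BrCH2CH2Br, TMSCl), LiCl, THF, 50 °C; then 11, Pd(PPh3)4 (5 mol %), THF, 0 °C to rt
Reagents that add atoms: none
Why: Negishi acylation: Pd(0) adds oxidatively into the C(acyl)–Cl bond of 11, the primary alkylzinc 12 transmetalates, and reductive elimination forms the C3–C1' bond as a ketone; the closest known type is the Pd-catalysed acylation of functionalised alkylzinc halides with acid chlorides. The step closes no ring and creates no stereocentre; it joins all carbons of the target except one methyl and fixes C3 at the ketone level with the chain already attached, which is what allows the methyl to be delivered last and axially in step 10. The acyl chloride must react in preference to the butenolide enoate and the lactone carbonyl, which the non-basic, weakly nucleophilic RZnBr secures. The quaternary C5 of the butenolide (C4a of the target) must survive, which the neutral conditions secure because no base is present to open the β-acyloxy ketone by E1cB. The (E,E,E)-triene should stay untouched because neither Pd–H nor radical species are generated.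

Step 9
Reactants: 13 (5S)-5-methyl-5-[(11E,13E,15E)-2-oxooctadeca-11,13,15-trien-1-yl]furan-2(5H)-one
Product: 15 (4aS,7aS)-3-[(9E,11E,13E)-hexadeca-9,11,13-trien-1-yl]-3-methoxy-4a-methyltetrahydro-3H-furo[3,2-c][1,2]dioxin-6(4H)-one (both C3 anomers), via methoxy hydroperoxide 14 (not isolated)
Conditions: urea·H2O2, Sc(OTf)3 (10 mol %), MeOH, rt; then solvent switch, Et2NH, CF3CH2OH, rt
Reagents that add atoms: hydrogen peroxide (as urea adduct) OO; methanol CO
Why: Lewis-acid-catalysed perhydrolysis of the ketone in methanol gives the α-methoxy hydroperoxide, whose OOH group then adds under amine catalysis to the butenolide β-carbon in a reversible 6-exo-trig oxa-Michael closure (a hydroperoxyketalisation/peroxy-Michael sequence known for keto enoates); the tether from C4a allows only the cis-fused ring, which sets C7a (H cis to the C4a methyl), and the ketal carbon stays an anomeric mixture that step 10 converges.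

Step 10
Reactants: 15 (4aS,7aS)-3-[(9E,11E,13E)-hexadeca-9,11,13-trien-1-yl]-3-methoxy-4a-methyltetrahydro-3H-furo[3,2-c][1,2]dioxin-6(4H)-one (both C3 anomers)
Product: 16 (3S,4aS,7aS)-3-[(9E,11E,13E)-hexadeca-9,11,13-trien-1-yl]-3,4a-dimethyltetrahydro-3H-furo[3,2-c][1,2]dioxin-6(4H)-one
Conditions: AlMe3 (4 equiv), TMSOTf (20 mol %), CH2Cl2, −78 to −30 °C; Rochelle salt work-up
Reagents that add atoms: trimethylaluminium C[Al](C)C
Why: Proposed new method: TMSOTf/AlMe3 should ionise the exocyclic C3–OMe bond of either anomer to the same cyclic peroxycarbenium ion (stabilised by O2), which adopts the half-chair with C4a–O pseudoaxial and C4a–CH3 pseudoequatorial, and the methylaluminate transfers CH3 to C3 along the axial trajectory on the face syn to that oxygen, so the new methyl ends up axial and cis to the C7 methylene with the chain equatorial, i.e. (3S) (stereoconvergent, substrate-controlled); the closest known reaction types are the Lewis-acid-mediated substitution of 3-alkoxy-1,2-dioxanes and -dioxolanes by allylsilanes, silyl enol ethers and silanes via peroxycarbenium ions, and the AlMe3 C-methylation of anomeric acetals and fluorides in peroxide-containing trioxanes, whereas an organoaluminium nucleophile has not been shown on a peroxyketal.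

**Compound list**

1 | (2E,4E)-hepta-2,4-dienal | CC/C=C/C=C/C=O | starting material
2 | (2E,4E)-hepta-2,4-dien-1-ol | CC/C=C/C=C/CO | intermediate
3 | (2E,4E)-1-bromohepta-2,4-diene | CC/C=C/C=C/CBr | intermediate
4 | diethyl [(2E,4E)-hepta-2,4-dien-1-yl]phosphonate | CC/C=C/C=C/CP(=O)(OCC)OCC | intermediate
5 | 9-bromononan-1-ol | OCCCCCCCCCBr | starting material
6 | 9-bromononanal | O=CCCCCCCCCBr | intermediate
7 | (3E,5E,7E)-16-bromohexadeca-3,5,7-triene | CC/C=C/C=C/C=C/CCCCCCCCBr | intermediate
8 | 4-methylcatechol (4-methylbenzene-1,2-diol) | Cc1ccc(O)c(O)c1 | starting material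
9 | 3-methyl-cis,cis-muconic acid, (2Z,4Z)-3-methylhexa-2,4-dienedioic acid | OC(=O)/C=C(C)\C=C/C(=O)O | intermediate
10 | (S)-4-methylmuconolactone, 2-[(2S)-2-methyl-5-oxo-2,5-dihydrofuran-2-yl]acetic acid | OC(=O)C[C@]1(C)OC(=O)C=C1 | intermediate
11 | 2-[(2S)-2-methyl-5-oxo-2,5-dihydrofuran-2-yl]acetyl chloride | O=C(Cl)C[C@]1(C)OC(=O)C=C1 | intermediate
12 | [(9E,11E,13E)-hexadeca-9,11,13-trien-1-yl]zinc bromide | CC/C=C/C=C/C=C/CCCCCCCC[Zn]Br | intermediate
13 | (5S)-5-methyl-5-[(11E,13E,15E)-2-oxooctadeca-11,13,15-trien-1-yl]furan-2(5H)-one | CC/C=C/C=C/C=C/CCCCCCCCC(=O)C[C@]1(C)OC(=O)C=C1 | intermediate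
14 | (5S)-5-[(11E,13E,15E)-2-hydroperoxy-2-methoxyoctadeca-11,13,15-trien-1-yl]-5-methylfuran-2(5H)-one (both C2' epimers) | CC/C=C/C=C/C=C/CCCCCCCCC(OC)(OO)C[C@]1(C)OC(=O)C=C1 | intermediate
15 | (4aS,7aS)-3-[(9E,11E,13E)-hexadeca-9,11,13-trien-1-yl]-3-methoxy-4a-methyltetrahydro-3H-furo[3,2-c][1,2]dioxin-6(4H)-one (both C3 anomers) | CC/C=C/C=C/C=C/CCCCCCCCC1(OC)C[C@]2(C)OC(=O)C[C@@H]2OO1 | intermediate
16 | (3S,4aS,7aS)-3-[(9E,11E,13E)-hexadeca-9,11,13-trien-1-yl]-3,4a-dimethyltetrahydro-3H-furo[3,2-c][1,2]dioxin-6(4H)-one | CC/C=C/C=C/C=C/CCCCCCCC[C@@]1(C)C[C@]2(C)OC(=O)C[C@@H]2OO1 | target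

**Totals**

Total step count: 10. Longest linear sequence: 7 steps (steps 1, 2, 3, 5, 8, 9, 10).

**Steps most likely to fail**

1. Step 10 (Proposed new method). Instead of methyl transfer to C3, the Lewis acid may trigger heterolysis of the O–O bond (Hock-type fragmentation), the aluminium reagent may attack a peroxide oxygen, or the cation may be captured by the triene or lose a proton to an enol peroxide. The fallback uses known chemistry: Mukaiyama–Isayama hydroperoxysilylation of a 1,1-disubstituted alkene, then oxa-Michael closure. The triene is added last because a cobalt hydride would also attack it, and C3 is not controlled, so the epimers must be separated. It sets out from 11 and 5 and comes back at 16. 9-Bromononan-1-ol 5 is silylated (TBSCl, imidazole, DMF) to tert-butyl[(9-bromononyl)oxy]dimethylsilane F1, which is converted with Zn/LiCl into {9-[(tert-butyldimethylsilyl)oxy]nonyl}zinc bromide F2 and acylated with 11 under the conditions of step 8 to the ketone (5S)-5-{11-[(tert-butyldimethylsilyl)oxy]-2-oxoundecyl}-5-methylfuran-2(5H)-one F3. Takai–Lombardo methylenation (Zn, CH2Br2, TiCl4) gives the alkene (5S)-5-{11-[(tert-butyldimethylsilyl)oxy]-2-methylideneundecyl}-5-methylfuran-2(5H)-one F4. Hydroperoxysilylation (Co(thd)2, O2, Et3SiH, ClCH2CH2Cl) gives the tertiary triethylsilyl peroxide F5. K2CO3 in MeOH frees the tertiary hydroperoxide F6, which Et2NH in CF3CH2OH closes to the cis-fused (3S)-peroxylactone silyl ether F7 and its (3R)-epimer F8; these are separated by chromatography. HF·pyridine converts F7 into the primary alcohol F9, Dess–Martin oxidation gives the aldehyde F10, and Horner–Wadsworth–Emmons olefination with 4 (LiHMDS, THF, −78 °C) gives 16.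

2. Step 9. Perhydrolysis may stall, so that free β-acyloxy ketone reaches the amine stage and opens by E1cB (erosion of configuration at C4a), or the Lewis-acidic methanol may solvolyse the butenolide. The fallback avoids the Lewis acid/methanol stage and uses a bis-hydroperoxide as the nucleophile. It sets out from 13 and comes back at 15. Ketone 13 is converted with aqueous H2O2 and catalytic I2 in MeCN into the gem-dihydroperoxide F11. Et2NH in CF3CH2OH closes one OOH group onto the butenolide to give the 3-hydroperoxy-1,2-dioxane F12. PPh3 (1 equiv, 0 °C) reduces only the exocyclic hydroperoxide to the peroxyhemiketal F13, and PPTS in MeOH gives 15.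

3. Step 6. Turnover of the cycloisomerase with the methyl-substituted muconate may be slow or inhibited, so that non-enzymatic lactonisation of 9 erodes the enantiomeric purity, or the enzyme at hand may deliver the other antipode. The fallback is a chiral-pool synthesis that does not start from a route compound: it replaces 8 by commercial (S)-citramalic acid F14 and comes back at 10. F14 is converted with 2,2-dimethoxypropane/PPTS into the dioxolanone acid 2-[(4S)-2,2,4-trimethyl-5-oxo-1,3-dioxolan-4-yl]acetic acid F15 and esterified (tBuOH, EDC, DMAP) to the tert-butyl ester F16. DIBAL-H at −78 °C reduces the dioxolanone to the lactol F17. Ph3P=CHCO2Me in MeOH gives the (Z)-4-hydroxy enoate F18 with loss of acetone, and PPTS in toluene lactonises it to the butenolide ester F19. TFA in CH2Cl2 cleaves the tert-butyl ester to give 10.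

Further compounds
F1 | step 10 | tert-butyl[(9-bromononyl)oxy]dimethylsilane | CC(C)(C)[Si](C)(C)OCCCCCCCCCBr
F2 | step 10 | {9-[(tert-butyldimethylsilyl)oxy]nonyl}zinc bromide | CC(C)(C)[Si](C)(C)OCCCCCCCCC[Zn]Br
F3 | step 10 | (5S)-5-{11-[(tert-butyldimethylsilyl)oxy]-2-oxoundecyl}-5-methylfuran-2(5H)-one | CC(C)(C)[Si](C)(C)OCCCCCCCCCC(=O)C[C@]1(C)OC(=O)C=C1
F4 | step 10 | (5S)-5-{11-[(tert-butyldimethylsilyl)oxy]-2-methylideneundecyl}-5-methylfuran-2(5H)-one | CC(C)(C)[Si](C)(C)OCCCCCCCCCC(=C)C[C@]1(C)OC(=O)C=C1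
F5 | step 10 | (5S)-5-{11-[(tert-butyldimethylsilyl)oxy]-2-methyl-2-[(triethylsilyl)peroxy]undecyl}-5-methylfuran-2(5H)-one (both C2' epimers) | CC(C)(C)[Si](C)(C)OCCCCCCCCCC(C)(OO[Si](CC)(CC)CC)C[C@]1(C)OC(=O)C=C1
F6 | step 10 | (5S)-5-{11-[(tert-butyldimethylsilyl)oxy]-2-hydroperoxy-2-methylundecyl}-5-methylfuran-2(5H)-one (both C2' epimers) | CC(C)(C)[Si](C)(C)OCCCCCCCCCC(C)(OO)C[C@]1(C)OC(=O)C=C1
F7 | step 10 | (3S,4aS,7aS)-3-{9-[(tert-butyldimethylsilyl)oxy]nonyl}-3,4a-dimethyltetrahydro-3H-furo[3,2-c][1,2]dioxin-6(4H)-one | CC(C)(C)[Si](C)(C)OCCCCCCCCC[C@@]1(C)C[C@]2(C)OC(=O)C[C@@H]2OO1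
F8 | step 10 | (3R,4aS,7aS)-3-{9-[(tert-butyldimethylsilyl)oxy]nonyl}-3,4a-dimethyltetrahydro-3H-furo[3,2-c][1,2]dioxin-6(4H)-one | CC(C)(C)[Si](C)(C)OCCCCCCCCC[C@]1(C)C[C@]2(C)OC(=O)C[C@@H]2OO1
F9 | step 10 | (3S,4aS,7aS)-3-(9-hydroxynonyl)-3,4a-dimethyltetrahydro-3H-furo[3,2-c][1,2]dioxin-6(4H)-one | OCCCCCCCCC[C@@]1(C)C[C@]2(C)OC(=O)C[C@@H]2OO1
F10 | step 10 | 9-[(3S,4aS,7aS)-3,4a-dimethyl-6-oxohexahydro-3H-furo[3,2-c][1,2]dioxin-3-yl]nonanal | O=CCCCCCCCC[C@@]1(C)C[C@]2(C)OC(=O)C[C@@H]2OO1
F11 | step 9 | (5S)-5-[(11E,13E,15E)-2,2-dihydroperoxyoctadeca-11,13,15-trien-1-yl]-5-methylfuran-2(5H)-one | CC/C=C/C=C/C=C/CCCCCCCCC(OO)(OO)C[C@]1(C)OC(=O)C=C1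
F12 | step 9 | (4aS,7aS)-3-[(9E,11E,13E)-hexadeca-9,11,13-trien-1-yl]-3-hydroperoxy-4a-methyltetrahydro-3H-furo[3,2-c][1,2]dioxin-6(4H)-one (both C3 anomers) | CC/C=C/C=C/C=C/CCCCCCCCC1(OO)C[C@]2(C)OC(=O)C[C@@H]2OO1
F13 | step 9 | (4aS,7aS)-3-[(9E,11E,13E)-hexadeca-9,11,13-trien-1-yl]-3-hydroxy-4a-methyltetrahydro-3H-furo[3,2-c][1,2]dioxin-6(4H)-one (both C3 anomers) | CC/C=C/C=C/C=C/CCCCCCCCC1(O)C[C@]2(C)OC(=O)C[C@@H]2OO1
F14 | step 6 | (S)-citramalic acid, (2S)-2-hydroxy-2-methylbutanedioic acid | C[C@](O)(CC(=O)O)C(=O)O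
F15 | step 6 | 2-[(4S)-2,2,4-trimethyl-5-oxo-1,3-dioxolan-4-yl]acetic acid | C[C@@]1(CC(=O)O)OC(C)(C)OC1=O
F16 | step 6 | tert-butyl 2-[(4S)-2,2,4-trimethyl-5-oxo-1,3-dioxolan-4-yl]acetate | C[C@@]1(CC(=O)OC(C)(C)C)OC(C)(C)OC1=O
F17 | step 6 | tert-butyl 2-[(4S)-5-hydroxy-2,2,4-trimethyl-1,3-dioxolan-4-yl]acetate (both C5 epimers) | C[C@@]1(CC(=O)OC(C)(C)C)OC(C)(C)OC1O
F18 | step 6 | 6-tert-butyl 1-methyl (2Z,4S)-4-hydroxy-4-methylhex-2-enedioate | COC(=O)/C=C\[C@@](C)(O)CC(=O)OC(C)(C)C
F19 | step 6 | tert-butyl 2-[(2S)-2-methyl-5-oxo-2,5-dihydrofuran-2-yl]acetate | CC(C)(C)OC(=O)C[C@]1(C)OC(=O)C=C1
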